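Retrosynthesis: ring C is opened at C4–C4a, an acylation of an enol-ether carbon by the C2–C3–C4 acid side chain. Ring A is then cut at C6–C7 and C4a–C5, with C7–C8 broken and re-made on the way, giving a 3-alkoxy-4,4-diprenylcyclobutenone and methoxyacetylene.
Enabling feature: ring A is a cyclohexa-2,4-dienone (C7=O, C5=C6, C4a=C8a) whose only sp3 carbon, C8, is quaternary and carries both prenyl groups. It is therefore the primary product of a dienylketene 6π closure and has no hydrogen at C8 with which to become a phenol.
The cyclobutenone is cut at the vinylic C8a–O1 bond (alkoxy exchange with a chiral hydroxy ester), then into diprenylketene and ethoxyacetylene. The ketene derives from diethyl malonate and prenyl bromide.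
Forward order: C8 with its two prenyl groups, the four-membered ring, the O1 side chain, ring A (step 8), ring C (step 10).
Stereochemistry: C2 is the only stereocentre and is bought as methyl (S)-3-hydroxy-3-phenylpropanoate. None of its bonds is broken afterwards, and base is avoided after step 6 to prevent β-elimination.

Key step: step 8

Remark: flavanone numbering (O1, C2, C3, C4, C4a, C5–C8, C8a) is used for these atoms in all precursors. R* stands for (S)-3-methoxy-3-oxo-1-phenylpropyl. Methoxyacetylene is assumed to need fresh preparation because it stores poorly.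

Step 1
Reactants: 1 diethyl malonate; 2 prenyl bromide (1-bromo-3-methylbut-2-ene)
Product: 3 diethyl 2,2-bis(3-methylbut-2-en-1-yl)malonate
Conditions: NaH (2.4 equiv), 2 (2.4 equiv), THF, 0 °C → reflux
Reagents that add atoms: none
Why: Twofold SN2 alkylation of the malonate enolate by a reactive primary allylic bromide (malonic ester synthesis) assembles the future C8 with both prenyl groups and creates no stereocentre.

Step 2
Reactants: 3 diethyl 2,2-bis(3-methylbut-2-en-1-yl)malonate
Product: 4 2,2-bis(3-methylbut-2-en-1-yl)malonic acid
Conditions: KOH (6 equiv), EtOH/H2O, reflux; then aq HCl, 0 °C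
Reagents that add atoms: potassium hydroxide, [K+].[OH-]
Why: Saponification of the hindered geminal diester with hot aqueous-ethanolic KOH is standard and leaves the isolated trisubstituted alkenes untouched.

Step 3
Reactants: 4 2,2-bis(3-methylbut-2-en-1-yl)malonic acid
Product: 5 5-methyl-2-(3-methylbut-2-en-1-yl)hex-4-enoic acid (diprenylacetic acid)
Conditions: neat, 165 °C, argon, until CO2 evolution ends
Reagents that add atoms: none
Why: A geminal diacid loses CO2 on heating through a cyclic six-membered transition state (second half of the malonic ester synthesis), and no strong acid is present that could lactonize the γ,δ-unsaturated acid.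

Step 4
Reactants: 5 diprenylacetic acid
Product: 6 5-methyl-2-(3-methylbut-2-en-1-yl)hex-4-enoyl chloride (diprenylacetyl chloride)
Conditions: (COCl)2 (1.3 equiv), DMF (cat.), CH2Cl2, 0 °C → rt; evaporate
Reagents that add atoms: oxalyl chloride, O=C(Cl)C(=O)Cl
Why: Chlorination through the catalytic Vilsmeier-type chloroiminium salt runs at or below room temperature with gaseous by-products only, the usual way to acid chlorides of alkene-bearing acids.

Step 5
Reactants: 6 diprenylacetyl chloride; 7 ethoxyacetylene
Product: 9 3-ethoxy-4,4-bis(3-methylbut-2-en-1-yl)cyclobut-2-en-1-one, via diprenylketene 8 (not isolated)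
Conditions: 7 (2.5 equiv, solution in hexanes), Et3N (1.5 equiv), Et2O, 35 °C
Reagents that add atoms: none
Why: Dehydrochlorination gives the dialkylketene, which is trapped as it forms by the ynol ether in a thermal [2+2] cycloaddition whose polarity (CH carbon of 7 to the ketene carbonyl carbon) places OEt next to the quaternary carbon, the established access to 3-ethoxy-4,4-dialkylcyclobutenones; the one-carbon spacer keeps the prenyl alkenes out of reach of the ketene.

Step 6
Reactants: 9 3-ethoxy-4,4-bis(3-methylbut-2-en-1-yl)cyclobut-2-en-1-one; 10 methyl (S)-3-hydroxy-3-phenylpropanoate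
Product: 11 methyl (S)-3-{[4,4-bis(3-methylbut-2-en-1-yl)-3-oxocyclobut-1-en-1-yl]oxy}-3-phenylpropanoate
Conditions: 10 (2 equiv), camphorsulfonic acid (10 mol %), 5 Å molecular sieves, toluene, 60 °C
Reagents that add atoms: none
Why: Acid-catalysed addition–elimination at the β-carbon of the vinylogous ester (transetherification, as practised with 3-alkoxyenones and squarates) is driven by trapping of ethanol, exchanges only the vinylic C–O bond so that the carbinol C–O bond and the (S) configuration of 10 are retained, and runs below the temperature at which the cyclobutenone would open and acylate the alcohol.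

Step 7
Reactants: 12 chloroacetaldehyde dimethyl acetal (2-chloro-1,1-dimethoxyethane)
Product: 14 methoxyacetylene, via sodium methoxyacetylide 13 (not isolated)
Conditions: NaNH2 (3.2 equiv), liquid NH3, −33 °C; then saturated aq NaCl, −20 °C; distil into a −78 °C trap
Reagents that add atoms: none
Why: NaNH2 removes HCl and then MeOH from the chloroacetal and deprotonates the alkyne, and protonation of the acetylide on quenching frees the ynol ether, which is the standard preparation of alkoxyacetylenes; lacking a β-hydrogen in its alkyl group, 14 cannot decay by the retro-ene path open to 7.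

Step 8
Reactants: 11 methyl (S)-3-{[4,4-bis(3-methylbut-2-en-1-yl)-3-oxocyclobut-1-en-1-yl]oxy}-3-phenylpropanoate; 14 methoxyacetylene
Product: 18 methyl (S)-3-{[3-methoxy-5-oxo-6,6-bis(3-methylbut-2-en-1-yl)cyclohexa-1,3-dien-1-yl]oxy}-3-phenylpropanoate (ring A dienone), via vinylketene 15 (not isolated), via vinylcyclobutenone 16 (not isolated), via dienylketene 17 (not isolated)
Conditions: 14 (10 equiv, about 2 M), MeCN, hν (254 nm, quartz), 0 °C; evaporate excess 14 and MeCN; then toluene, 100 °C
Reagents that add atoms: none
Why: Proposed new method: light opens the C7–C8 bond of 11 (4π electrocyclic opening, a known photoreaction of cyclobutenones) to vinylketene 15, whose ketene C=C adds 14 in a [2+2] cycloaddition that forms C6–C7 and C4a–C5, and on heating the resulting 16 opens conrotatorily (C7–C4a breaks) to dienylketene 17, which closes ring A by a disrotatory 6π electrocyclization that re-forms C7–C8. The closest known reaction type is the Danheiser benzannulation of cyclobutenones with alkoxyacetylenes, in whose photochemical variant the vinylketene is likewise made by light and the cascade is finished by heating; new is a diene terminus (C8) with two carbon substituents, so that the primary cyclohexa-2,4-dienone has no hydrogen to lose and is itself the product. The last closure is the thermal reverse of the well-studied photochemical opening of 6,6-disubstituted cyclohexa-2,4-dienones to dienylketenes, which argues that a fully substituted C8 does not block it. Regioselectivity (OMe on C5 and H on C6) is secured by polarity, because the nucleophilic CH carbon of 14 bonds to the electrophilic ketene carbon C7. Chemoselectivity over the intramolecular [2+2] addition of the ketene to the cis prenyl double bond is sought by making 15 at 0 °C in polar MeCN that is about 2 M in the far more nucleophilic ynol ether, conditions that favour the bimolecular low-enthalpy pathway, avoid the temperatures above 130 °C expected for thermal opening of a push-pull 4,4-dialkylcyclobutenone, and keep 18 below the onset of a Cope shift of prenyl to C4a. No stereocentre is created in 18 (the C4a centre of 16 is transient and becomes sp2 again) and C2 is a remote spectator.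

Step 9
Reactants: 18 ring A dienone methyl ester
Product: 19 (S)-3-{[3-methoxy-5-oxo-6,6-bis(3-methylbut-2-en-1-yl)cyclohexa-1,3-dien-1-yl]oxy}-3-phenylpropanoic acid
Conditions: Me3SnOH (5 equiv), 1,2-dichloroethane, 65 °C; then cold 0.5 M aq HCl wash
Reagents that add atoms: trimethyltin hydroxide, C[Sn](C)(C)O
Why: Me3SnOH cleaves methyl esters by tin-assisted acyl–oxygen cleavage under essentially neutral conditions, which should avoid the E1cB loss of the vinylogous carboxylate O1 from C2 that aqueous hydroxide would trigger and should leave the vinylogous ester OMe at C5 in place.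

Step 10
Reactants: 19 (S)-3-{[3-methoxy-5-oxo-6,6-bis(3-methylbut-2-en-1-yl)cyclohexa-1,3-dien-1-yl]oxy}-3-phenylpropanoic acid
Product: 22 Griffinone A [(S)-5-methoxy-8,8-bis(3-methylbut-2-en-1-yl)-2-phenyl-2,3-dihydro-4H-chromene-4,7(8H)-dione], via acid chloride 20 (not isolated), via acyl triflate 21 (not isolated)
Conditions: 1-chloro-N,N,2-trimethylprop-1-en-1-amine (1.1 equiv), CH2Cl2, 0 °C; then AgOTf (1.2 equiv), 2,6-di-tert-butyl-4-methylpyridine (1.5 equiv), CH2Cl2 (2 mM), −40 → 0 °C
Reagents that add atoms: none
Why: Intramolecular Friedel–Crafts-type C-acylation of the enol-ether carbon C4a (six-membered closure, the dearomatized counterpart of the cyclization of 3-aryloxy-3-phenylpropanoic acids to flavanones): the neutral chloroenamine makes the acid chloride without acid or base, AgOTf raises it to the acyl triflate needed for a donor–acceptor diene of reduced nucleophilicity, only C4a lies within reach of the tether, high dilution holds back intermolecular attack at C6, the hindered pyridine takes up TfOH so that the prenyl groups and the benzylic C2–O1 bond are spared, and C2 is not touched.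

Compound list
1 | diethyl malonate | CCOC(=O)CC(=O)OCC | starting material
2 | prenyl bromide | CC(C)=CCBr | starting material
3 | diethyl 2,2-bis(3-methylbut-2-en-1-yl)malonate | CCOC(=O)C(CC=C(C)C)(CC=C(C)C)C(=O)OCC | intermediate
4 | 2,2-bis(3-methylbut-2-en-1-yl)malonic acid | OC(=O)C(CC=C(C)C)(CC=C(C)C)C(=O)O | intermediate
5 | 5-methyl-2-(3-methylbut-2-en-1-yl)hex-4-enoic acid | OC(=O)C(CC=C(C)C)CC=C(C)C | intermediate
6 | 5-methyl-2-(3-methylbut-2-en-1-yl)hex-4-enoyl chloride | ClC(=O)C(CC=C(C)C)CC=C(C)C | intermediate
7 | ethoxyacetylene | CCOC#C | starting material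
8 | diprenylketene [5-methyl-2-(3-methylbut-2-en-1-yl)hexa-1,4-dien-1-one] | O=C=C(CC=C(C)C)CC=C(C)C | intermediate
9 | 3-ethoxy-4,4-bis(3-methylbut-2-en-1-yl)cyclobut-2-en-1-one | CCOC1=CC(=O)C1(CC=C(C)C)CC=C(C)C | intermediate
10 | methyl (S)-3-hydroxy-3-phenylpropanoate | COC(=O)C[C@H](O)c1ccccc1 | starting material
11 | methyl (S)-3-{[4,4-bis(3-methylbut-2-en-1-yl)-3-oxocyclobut-1-en-1-yl]oxy}-3-phenylpropanoate | O=C1C=C(O[C@@H](CC(=O)OC)c2ccccc2)C1(CC=C(C)C)CC=C(C)C | intermediate
12 | chloroacetaldehyde dimethyl acetal | COC(CCl)OC | starting material
13 | sodium methoxyacetylide | COC#[C-].[Na+] | intermediate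
14 | methoxyacetylene | COC#C | intermediate
15 | vinylketene O=C7=C4aH–C8a(OR*)=C8(prenyl)2 | O=C=CC(O[C@@H](CC(=O)OC)c1ccccc1)=C(CC=C(C)C)CC=C(C)C | intermediate
16 | 3-methoxy-4-[1-(OR*)-2,2-diprenylvinyl]cyclobut-2-en-1-one, both epimers at the ring CH (C4a) | COC1=CC(=O)C1C(O[C@@H](CC(=O)OC)c2ccccc2)=C(CC=C(C)C)CC=C(C)C | intermediate
17 | dienylketene O=C7=C6H–C5(OMe)=C4aH–C8a(OR*)=C8(prenyl)2, C6 and C8a cis on C5=C4a | O=C=C/C(OC)=C\C(O[C@@H](CC(=O)OC)c1ccccc1)=C(CC=C(C)C)CC=C(C)C | intermediate
18 | methyl (S)-3-{[3-methoxy-5-oxo-6,6-bis(3-methylbut-2-en-1-yl)cyclohexa-1,3-dien-1-yl]oxy}-3-phenylpropanoate | COC1=CC(=O)C(CC=C(C)C)(CC=C(C)C)C(O[C@@H](CC(=O)OC)c2ccccc2)=C1 | intermediate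
19 | (S)-3-{[3-methoxy-5-oxo-6,6-bis(3-methylbut-2-en-1-yl)cyclohexa-1,3-dien-1-yl]oxy}-3-phenylpropanoic acid | COC1=CC(=O)C(CC=C(C)C)(CC=C(C)C)C(O[C@@H](CC(=O)O)c2ccccc2)=C1 | intermediate
20 | acid chloride of 19 | COC1=CC(=O)C(CC=C(C)C)(CC=C(C)C)C(O[C@@H](CC(=O)Cl)c2ccccc2)=C1 | intermediate
21 | mixed carboxylic trifluoromethanesulfonic anhydride (acyl triflate) of 19 | COC1=CC(=O)C(CC=C(C)C)(CC=C(C)C)C(O[C@@H](CC(=O)OS(=O)(=O)C(F)(F)F)c2ccccc2)=C1 | intermediate
22 | Griffinone A | COC1=CC(=O)C(CC=C(C)C)(CC=C(C)C)C2=C1C(=O)C[C@@H](c1ccccc1)O2 | target

Total step count: 10. Longest linear sequence: 9 steps (steps 1–6 and 8–10, from diethyl malonate). Step 7 is a one-step side branch.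

Steps most likely to fail

**Step 8.**
- The photogenerated ketene may be consumed by intramolecular [2+2] addition to the neighbouring prenyl double bond, or by a second addition of the alkyne.
- Secondary photolysis may erode the intermediates.
- Inward rotation of the bulky alkenyl group in the second ring opening may need a temperature at which prenyl migration with aromatization sets in.

The fallback uses known chemistry and makes ring A by dearomatization instead of annulation. It sets out from prenyl bromide 2. Commercial 5-methoxyresorcinol is C-alkylated twice with 2 at the carbon between its two hydroxyl groups (KOH, H2O/MeOH, 0 °C). This is a base-mediated dearomative prenylation of the kind used for prenylated phloroglucinols. After separation from regioisomers it should give 5-hydroxy-3-methoxy-6,6-bis(3-methylbut-2-en-1-yl)cyclohexa-2,4-dien-1-one F1. The anion of this vinylogous acid is symmetric, so a Mitsunobu etherification can give only one O-alkyl product. With commercial methyl (R)-3-hydroxy-3-phenylpropanoate (PPh3, DIAD, toluene, 0 °C), which reacts with inversion at the carbinol carbon, that product is 18, where the route is rejoined.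

**Step 10.**
- C4a is an attenuated nucleophile, so ionization or β-elimination at the benzylic C2–O1 bond may outrun the acylation. That would mean loss of the side chain or erosion of the configuration.
- Intermolecular acylation at C6 may compete.

The fallback closes ring C at O1–C2 instead of C4–C4a. It sets out from 18. DBU (CH2Cl2, rt) deliberately triggers the E1cB cleavage and frees 5-hydroxy-3-methoxy-6,6-bis(3-methylbut-2-en-1-yl)cyclohexa-2,4-dien-1-one F1. O-acylation with cinnamoyl chloride and Et3N should give 3-methoxy-5-oxo-6,6-bis(3-methylbut-2-en-1-yl)cyclohexa-1,3-dien-1-yl (E)-3-phenylprop-2-enoate F2. The 4-(dimethylamino)pyridine-catalysed O-to-C acyl shift known for enol esters of cyclic 1,3-diones then moves the cinnamoyl group to C4a, which is equivalent to C6 in the symmetric anion. This should give 5-hydroxy-3-methoxy-6,6-bis(3-methylbut-2-en-1-yl)-4-[(E)-3-phenylprop-2-enoyl]cyclohexa-2,4-dien-1-one F3. An enantioselective intramolecular oxa-Michael addition of the C8a hydroxyl then sets C2 under catalyst control and arrives at 22. The catalyst is 1-[3,5-bis(trifluoromethyl)phenyl]-3-[(8α,9S)-6'-methoxycinchonan-9-yl]thiourea or its quinidine-derived pseudoenantiomer, whichever delivers the (S) product.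

**Step 6.**
- Addition of a hindered secondary alcohol next to the quaternary carbon may be slow and the exchange equilibrium unfavourable.
- Prolonged exposure to acid may dehydrate the β-hydroxy ester.

The fallback forms the same ether from the other side, by substitution at the carbinol carbon. It sets out from 9, which is hydrolysed (2 M aq HCl, THF, rt) to the strongly acidic enol 3-hydroxy-4,4-bis(3-methylbut-2-en-1-yl)cyclobut-2-en-1-one F4. The two oxygen atoms of this enol are equivalent. A Mitsunobu reaction with commercial methyl (R)-3-hydroxy-3-phenylpropanoate (PPh3, DIAD, THF, 0 °C) should proceed with inversion and return to the route at 11.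

Further compounds
F1 | step 8 | 5-hydroxy-3-methoxy-6,6-bis(3-methylbut-2-en-1-yl)cyclohexa-2,4-dien-1-one | COC1=CC(=O)C(CC=C(C)C)(CC=C(C)C)C(O)=C1
F2 | step 10 | 3-methoxy-5-oxo-6,6-bis(3-methylbut-2-en-1-yl)cyclohexa-1,3-dien-1-yl (E)-3-phenylprop-2-enoate | COC1=CC(=O)C(CC=C(C)C)(CC=C(C)C)C(OC(=O)/C=C/c2ccccc2)=C1
F3 | step 10 | 5-hydroxy-3-methoxy-6,6-bis(3-methylbut-2-en-1-yl)-4-[(E)-3-phenylprop-2-enoyl]cyclohexa-2,4-dien-1-one | COC1=CC(=O)C(CC=C(C)C)(CC=C(C)C)C(O)=C1C(=O)/C=C/c2ccccc2
F4 | step 6 | 3-hydroxy-4,4-bis(3-methylbut-2-en-1-yl)cyclobut-2-en-1-one | O=C1C=C(O)C1(CC=C(C)C)CC=C(C)C
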